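Readings and results come from a simulation with constants of no real substance.

Watch the solid.

| flask | X | E | remark | time |
|---|---|---|---|---|
| cedar | 5 mM | 0.80 equiv | run made earlier |  |
| oak | 20 mM | 0.80 equiv | run made earlier |  |
| flask | 10 mM | 0.800 equiv |  | 6.0 h |

| run | time / h | D / % | Q / % |
|---|---|---|---|
| cedar | 0.667 | 2.7 | 43.6 |
| cedar | 1.33 | 7.4 | 60.2 |
| cedar | 2.00 | 12.6 | 60.6 |
| cedar | 3.00 | 17.2 | 42.5 |
| cedar | 4.00 | 20.2 | 32.7 |
| cedar | 5.00 | 21.7 | 25.7 |
| oak | 0.667 | 2.9 | 9.2 |
| oak | 1.33 | 4.6 | 13.2 |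
| oak | 2.00 | 8.1 | 15.5 |
| oak | 3.00 | 9.8 | 16.3 |
| oak | 4.00 | 12.3 | 16.6 |
| oak | 5.00 | 13.6 | 16.9 |

(standard deviation of a reading: 0.5 percentage points)

- how much D there is at 6.0 h, in percent of the X charged
- concentration of Q in solution at 6.0 h, in percent of saturation

- I turn the question round. For cQ to stand near saturation at 6.0 h, solid X must still be present then, so X must dissolve on average slower than the charge over the time, 1.67 mM h⁻¹. E, at 0.800 equiv, is the limiting reagent, but I follow the solid here.
- The cedar run shows how fast X really goes. Its Q readings stand level at 60.2% and 60.6%, the second at 2.00 h, and have fallen to 42.5% by 3.00 h, so I take its 5 mM of X as dissolved at roughly 2.00 h. That gives a rough 2.50 mM h⁻¹, the dissolving pace: the X taken into solution per hour, on average, while solid lasts.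
- This pace is faster than the 1.67 mM h⁻¹ required, so I expect the solid in the flask to last about 4.00 h and cQ to be falling by 6.0 h.
- The forecast puts D at 25% and Q at 88% of saturation, with the solid “nearly gone but probably not quite”; on the solid it differs from my reckoning.

    Q + E → D (k = 0.790 M⁻¹ min⁻¹)
    X ⇌ Q, rate k2*(cs2 - [Q]) while solid is left; crystals form when [Q] > cs2 (solubility = 5.30 mM, k = 0.0150 min⁻¹)
    2 E → G (k = 0.530 M⁻¹ min⁻¹)
    2 Q → Z (k = 0.880 M⁻¹ min⁻¹)

- The flask gives 21.9% of D and 41.5% of saturation, 46 percentage points under the forecast, with X at 0% at 6.00 h. By 3.00 h it has dissolved at an average 2.42 mM h⁻¹, close to the pace from cedar and above the 1.67 mM h⁻¹ required. In the neighbour flask with 17 mM of X, charge over time is 2.83 mM h⁻¹, above the pace, and solid X still stands at 26.9% of its charge at 6.00 h.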